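The data are simulated from invented constants; the scatter is artificial.

common to all: L 11.1 mM; Z 78 µM
- larch: Q 37 mM; the very flask that is asked about, followed so far
- oak: Q 56 mM; run made earlier
- flask: Q 37 mM; time 20 h

| run | time / h | J / % | X / % |
|---|---|---|---|
| larch | 0.417 | 18.6 | 17.0 |
| larch | 0.833 | 34.8 | 13.7 |
| larch | 1.33 | 39.8 | 9.9 |
| larch | 2.50 | 40.8 | 9.6 |
| larch | 4.00 | 37.3 | 8.6 |
| larch | 8.00 | 35.0 | 9.2 |
| oak | 0.417 | 12.1 | 11.5 |
| oak | 1.00 | 33.4 | 12.7 |
| oak | 2.00 | 41.3 | 10.5 |
| oak | 4.00 | 40.5 | 9.1 |
| oak | 10.0 | 40.7 | 9.5 |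
| oak | 20.0 | 40.8 | 9.5 |

(standard deviation of a reading: 0.5 percentage points)

- given per volume of solution although it is solid: Q
- steps under discussion: G + L -> D; G + Z <-> X + Z; J + Z <-> G + Z; Q <-> G; X <-> J
- at the start none of Q is in solution

- time, not beyond 20 h, at which the flask holds most J
- the amount of J, in percent of the Q charged, at that time
- earliest time at which at least nineteen twentieths of that best amount are there
- latest time at which they still are

The amounts in oak stop moving: from 4.00 h to 20.0 h J reads 40.5 % to 40.8 %, inside a scatter of 0.5 percentage points, so I take the loss to D in oak as ended by the last reading and count turnovers. Each L turns once, carrying one G into D, which makes L the limiting reagent of that loss and puts the fraction L/Q of the charge into D when the loss has ended: 0.198 in oak, 0.300 in larch, the flask asked about. Of what stays out of D, oak's last reading has a part 0.509 as J; this end share of J is what I carry.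

Now turn the question round: what would let J in larch end as high as its top reading, 40.8 %? By the end share, L/Q would have to sit at oak's 0.198. Larch stands higher, by 0.102, so I expect J in larch to fall by 5.2 points from that reading and end at 35.6 %.

The forecast puts the top at 41.5 % at 1.9 h, with the window from 1.3 h to 3 h, and says “J overshoots because equilibration is faster than the loss to D”.

The flask gives 40.7 % at 1.74 h, with the window from 1.12 h to 3.25 h.

    G + L → D (k = 0.720 M⁻¹ min⁻¹)
    G + Z ⇌ X + Z, rate k2*[G]*[Z] forward; the back reaction follows from the equilibrium constant (K = 0.320, k = 3300 M⁻¹ min⁻¹)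
    J + Z ⇌ G + Z, rate k3*[Z]*[J] forward; the back reaction follows from the equilibrium constant (k = 200 M⁻¹ min⁻¹)
    Q ⇌ G, rate k4*(cs4 - [G]) while solid is left; crystals form when [G] > cs4 (solubility = 35.0 mM, k = 0.0680 min⁻¹)
    X ⇌ J (K = 4.20, k = 0.0110 min⁻¹)

At 20.0 h the flask holds J 35.3 % and D 30.0 %, with L at 0.0147 % of its charge, against my 35.6 %. The neighbouring flask, charged with 4.4 mM of L, has L/Q 0.119, so the same end share promises J 44.8 %. That flask ends with D 11.9 %, L 0 % and J 44.5 %. The best J of the neighbouring flask is higher than that end, at 45.9 %.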